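In a one-step world, substrate and reagent give target and the flask simply stops when one of them is spent, so I began there.

the same everywhere: substrate 1.4 M
- delta: reagent 1 M; run made earlier
- beta: reagent 2.3 M; run made earlier
- flask: reagent 1.54 M; time 12 d

- delta (time / d: target / %, side product / %): 0.833: 65, 10; 2.50: 72, 17; 4.00: 69, 19; 6.00: 71, 18; 10.0: 74, 25
- beta (time / d: target / %, side product / %): 2.08: 97, 5; 4.00: 95, 3; 6.00: 98, 4; 8.00: 97, 6; 10.0: 95, 4

(each reading ± 1.5 percentage points)

- how much target there is at 12 d, in percent of the substrate charged
- how much side product there is at 12 d, in percent of the substrate charged



1. From 2.50 d on, the delta target readings stayed near 72%, and the reagent charge there was 71.4% of the substrate charge, so I took one reagent per substrate. The flask has 1.10 substrate charges of reagent, so in the one-step world I reckoned 100% target for it, with 0.100 charge of reagent left.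

2. Next I added the side step. In delta, side product rose from 19% to 25% between 4.00 d and 10.0 d, so I let substrate form it without reagent. I then froze one number, the split number s: side product formed per target formed, when the reagent standing equals one substrate charge. It is a selectivity factor, and side per target goes as s divided by reagent left. Summed up, side product = s·ln(reagent charged/reagent left).

3. Beta, charged with 1.64 charges, averaged 96.4% target and 4.40% side product, which read as s = 0.0498. On delta's first reading this gives 12.0% side product; the reading was 10%.

4. Taking the flask's final reagent as 0.100 charge gave 11.9% side product. But in my scheme substrate that forms side product takes no reagent, so the reagent left is that charge plus the side product, and I fed each answer back: 8.03%, 9.00%, 8.74%.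

5. Beta's readings stayed flat within their scatter from 2.08 d to 10.0 d, so I added no later step. My reckoning left 91.3% target.

The forecast said 91% target (88% to 94%) and 9% side product (6% to 12%): “The flask has 1.1 equivalents of reagent, so substrate is consumed well before 12 d.”

The flask gave 92.7% target and 7.31% side product.

    substrate + reagent → target (k = 0.150 M⁻¹ h⁻¹)
    substrate → side product (k = 0.00830 h⁻¹)

At 12.0 d, 16% of the flask's reagent charge remained, and s with that amount gives 9.21% side product. A neighbouring flask charged with 0.92 M of reagent kept 0.033% of its own charge, so the same rule gives 39.9%, and that neighbouring flask holds 31.7% side product.

The runs are simulated on assumed constants.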